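Before you fit anything, decide which charge to count against the electrophile. Here, count the nucleophile.

all flasks: electrophile 0.20 M

| run | nucleophile | free base | remark | time |
|---|---|---|---|---|
| north | 1 equiv | 0.76 equiv | run made earlier |  |
| north-east | 1 equiv | 0.88 equiv | run made earlier |  |
| violet | 1.00 equiv | 1.10 equiv |  | 8.0 h |
| ochre | 1.00 equiv | 1.40 equiv |  | 8.0 h |

| run | time / h | electrophile / % | target / % |
|---|---|---|---|
| north | 0.500 | 48 | 53 |
| north | 1.00 | 37 | 62 |
| north | 1.50 | 32 | 66 |
| north | 2.50 | 31 | 74 |
| north | 3.00 | 31 | 73 |
| north | 4.00 | 26 | 75 |
| north-east | 0.500 | 50 | 51 |
| north-east | 1.00 | 35 | 62 |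
| north-east | 1.50 | 34 | 69 |
| north-east | 2.50 | 29 | 71 |
| north-east | 3.00 | 26 | 71 |
| north-east | 4.00 | 25 | 71 |

(each reading ± 1.5 percentage points)

* part of the electrophile that has reacted at the end, violet
* part of the electrophile that has reacted at the end, ochre
* what raising the equivalents of free base from its lowest to its highest value here does to the part of the electrophile that has reacted (changes below 5 percentage points count as none) (no change / it rises / it falls)

- acid set free is meant together with its crystals
- solid, in amounts per volume of the solution: crystals
- candidate steps: electrophile + nucleophile -> acid set free + target; nucleophile + acid set free <-> protonated nucleophile; acid set free + free base <-> salt of the base; 2 nucleophile -> self-condensation product; crystals <-> acid set free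

At their last readings, after 4.00 h, the two earlier runs have used on average 74.5% of the electrophile. The 1 percentage point between them is less than the scatter, although their free base differs. Define the nucleophile cost as the nucleophile charged per electrophile reacted at the stall. By that reading it stands at 1.34.

My bracket takes the free base to stay as indifferent in violet and ochre. The first step is written one-way, so the reacted electrophile, a reading with its scatter, gives the lower bound. The nucleophile charge gives a loose upper bound of 100%.

Logarithms of time tighten this. From 1.00 h to 4.00 h the electrophile in the two earlier runs fell on average 17 points per decade of time. From 0.500 h to 1.00 h the fall was 43 points per decade, steeper than the later slope. Carrying the later slope on to 8.0 h is therefore generous: it adds 5.2 points and gives a top of 79.8%, a cost of 1.25.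

The forecast gives 79% for violet, 79% for ochre and no change, holding it likeliest that “the nucleophile is lost to self-condensation, which is independent of base”. Its number lies inside my bracket, above the lower bound and below the estimated top.

Violet gives 74.8% and ochre 74.8%, so the trend is no change, at −0.03 points.

electrophile + nucleophile → acid set free + target (k = 0.240 M⁻¹ min⁻¹); nucleophile + acid set free ⇌ protonated nucleophile, settled at all times (K = 1300 M⁻¹); acid set free + free base ⇌ salt of the base, settled at all times (K = 1.00 × 10⁵ M⁻¹); 2 nucleophile → self-condensation product (k = 0.0610 M⁻¹ min⁻¹); crystals ⇌ acid set free, rate k5*(cs5 - [acid set free]) while solid is left; crystals form when [acid set free] > cs5 (solubility = 0.120 M, k = 0.510 min⁻¹) At the end ochre keeps 0.049% of its nucleophile, the limiting reagent, against 25% of its electrophile. The cost in violet comes to 1.34. Applied to a flask like ochre but charged with 0.400 equiv of nucleophile, the cost of 1.34 gives 29.9%. That flask reached 35.9%, a cost of 1.11.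

(The runs come from a simulation on assumed constants, noise included.)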